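**Strategy**

The plan rests on cutting the pyranone ring C at O1–C2 and at C3–C4. What lies between these bonds, C2 bearing the ring B aryl group and C3 bearing oxygen, is then a β-acyloxystyrene, and what remains on ring A (O1, C8a, C4a, C4) is an ortho-quinone methide with C4 at the methyl ether level. A single chiral-acid-catalysed oxa-[4+2] step unites a ring A salicylaldehyde dimethyl acetal (free 2-OH, silylated 4-OH, two prenyl groups) with the (E)-enol acetate of the silylated, prenylated ring B arylacetaldehyde; it makes both bonds, closes ring C and sets C2 and C3 trans in the 2R series. Deacetylation, C4 hydrolysis and oxidation, and desilylation follow.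

Key step: step 8

**Remarks and assumptions (chemistry only)**

- Prenyl means 3-methylbut-2-en-1-yl. Flavan numbering (O1, C2–C4, C4a, C5–C8, C8a; ring B primed) is used from step 8 on.
- Both phenols are carried as triisopropylsilyl (TIPS) ethers. They are inert to the chiral acid, should outlast carbonate in methanol and dilute aqueous acid, and leave together in the last step.
- The route is written for the catalyst enantiomer that gives the (2R,3S) series. The sense of induction cannot be derived for this substrate pair; it is to be established in a first experiment.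
- C4 of 13 is drawn as the all-trans epimer, the expected thermodynamic one under the acid. Either C4 epimer serves, because C4 becomes the carbonyl carbon.
- The descriptor at C3 is S as long as C4 is sp3 and becomes R in the ketone; the spatial arrangement is the same throughout.

**Route**

Step 1
Reactants: 1 2,4-dihydroxybenzaldehyde; 2 prenyl bromide (2.3 equiv)
Product: 3 2,4-dihydroxy-3,5-diprenylbenzaldehyde
Conditions: 10% aq. KOH, 0 °C to rt; chromatographic separation from mono-C- and O-prenylated material
Reagents that add atoms: none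
Why: C-alkylation of the ambident resorcinolate in water (aqueous-alkali C-prenylation), where hydrogen bonding to the oxygens steers the allyl bromide to C3 and C5, the only ring carbons ortho or para to both phenoxide oxygens.

Step 2
Reactants: 3 2,4-dihydroxy-3,5-diprenylbenzaldehyde
Product: 4 2-hydroxy-3,5-diprenyl-4-(triisopropylsilyloxy)benzaldehyde
Conditions: TIPSOTf (1.05 equiv), 2,6-lutidine, CH2Cl2, −40 to 0 °C
Reagents that add atoms: triisopropylsilyl trifluoromethanesulfonate, CC(C)[Si](C(C)C)(C(C)C)OS(=O)(=O)C(F)(F)F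
Why: Selective silyl ether formation at the 4-hydroxyl, the more acidic and free phenol (para to the formyl group), while the 2-hydroxyl is held in the hydrogen bond to the formyl oxygen; the reactive silyl triflate is chosen because both ortho positions are substituted.

Step 3
Reactants: 4 2-hydroxy-3,5-diprenyl-4-(triisopropylsilyloxy)benzaldehyde
Product: 5 6-(dimethoxymethyl)-2,4-diprenyl-3-(triisopropylsilyloxy)phenol (ring A salicylaldehyde dimethyl acetal)
Conditions: HC(OMe)3, MeOH, pyridinium p-toluenesulfonate (cat.), rt; solid K2CO3, filtration through basic alumina; used at once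
Reagents that add atoms: trimethyl orthoformate, COC(OC)OC; methanol, CO
Why: Acid-catalysed acetalisation driven by the orthoester as water scavenger, mild enough to leave the aryl silyl ether and the ortho-prenyl phenol untouched, and worked up without amine so that no base reaches the acid-catalysed key step.

Step 4
Reactants: 6 4-hydroxybenzaldehyde; 2 prenyl bromide (1.1 equiv)
Product: 7 4-hydroxy-3-prenylbenzaldehyde
Conditions: 10% aq. KOH, 0 °C to rt
Reagents that add atoms: none
Why: Aqueous-alkali ortho-C-prenylation of the phenoxide, the para position being blocked by the formyl group, with the O-prenyl ether as the separable by-product.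

Step 5
Reactants: 7 4-hydroxy-3-prenylbenzaldehyde
Product: 8 3-prenyl-4-(triisopropylsilyloxy)benzaldehyde
Conditions: TIPSCl, imidazole, DMF, rt
Reagents that add atoms: chlorotriisopropylsilane, CC(C)[Si](Cl)(C(C)C)C(C)C
Why: Standard phenol silylation; the triisopropylsilyl ether is preferred to a smaller silyl group because this less shielded aryl ether must later survive ylide, aqueous acid and carbonate in methanol.

Step 6
Reactants: 8 3-prenyl-4-(triisopropylsilyloxy)benzaldehyde
Product: 10 2-[3-prenyl-4-(triisopropylsilyloxy)phenyl]acetaldehyde, via methyl enol ether 9 (not isolated)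
Conditions: MeOCH2PPh3Cl, KOtBu, THF, 0 °C; then 2 M aq. HCl, 40 °C
Reagents that add atoms: (methoxymethyl)triphenylphosphonium chloride, COC[P+](c1ccccc1)(c1ccccc1)c1ccccc1.[Cl-]; water, O
Why: Wittig methoxymethylenation followed by acid hydrolysis of the enol ether is the standard one-carbon homologation of an aryl aldehyde, and the aryl silyl ether and the isolated trisubstituted alkene tolerate the dilute acid.

Step 7
Reactants: 10 2-[3-prenyl-4-(triisopropylsilyloxy)phenyl]acetaldehyde
Product: 11 (E)-2-[3-prenyl-4-(triisopropylsilyloxy)phenyl]vinyl acetate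
Conditions: Ac2O, KOAc (cat.), 110 °C; E isomer isolated by chromatography (AgNO3-doped silica if needed)
Reagents that add atoms: acetic anhydride, CC(=O)OC(C)=O
Why: O-acetylation of the aldehyde enol (enol ester formation) should give both alkene isomers, and only the E isomer is carried forward because it holds the trans relation needed between the aryl group on C2 and the oxygen on C3.

Step 8
Reactants: 5 ring A salicylaldehyde dimethyl acetal; 11 (E)-enol acetate (1.5 equiv)
Product: 13 (2R,3S,4R)-3-acetoxy-4-methoxy-6,8-diprenyl-7-(triisopropylsilyloxy)-2-[3-prenyl-4-(triisopropylsilyloxy)phenyl]chroman, via methoxy ortho-quinone methide 12 (not isolated)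
Conditions: the appropriate enantiomer of 3,3'-bis(2,4,6-triisopropylphenyl)-1,1'-binaphthyl-2,2'-diyl N-(trifluoromethanesulfonyl)phosphoramide (10 mol %), 5 Å MS, toluene, −40 °C; Et3N quench
Reagents that add atoms: none
Why: Proposed new method: the chiral acid ionises acetal 5 with loss of methanol to an ortho-hydroxyaryl oxocarbenium ion, the O-protonated form of methide 12, which stays hydrogen-bonded and ion-paired to the chiral anion; its electrophilic methide carbon (future C4) bonds to the acetoxy-bearing alkene carbon of 11 (future C3), because the para-silyloxyphenyl group stabilises positive charge on the neighbouring carbon far better than an acyloxy group could, and the phenolic oxygen O1 then bonds to that benzylic carbon (C2). The closest known reaction type is the Brønsted acid-catalysed inverse-demand oxa-[4+2] cycloaddition of ortho-quinone methides, made from ortho-hydroxybenzyl alcohols or salicylaldehyde acetals, with electron-rich styrenes, including enantioselective versions with chiral phosphoric acids and N-triflyl phosphoramides; new here are the enol ester as the two-carbon partner and the acetal-derived methoxy methide under asymmetric counter-anion control, and the stronger phosphoramide is chosen because an acetal must be ionised and the alkene offers no hydrogen-bond donor. Ring C closes as a six-membered ring by asynchronous [4+2] cycloaddition of the oxadiene O1=C8a–C4a=C4 across C2=C3 or, at the stepwise limit, by C4–C3 bond formation followed by collapse of the phenol oxygen onto the C2 benzylic cation. C2 and C3 are set together: their trans relation is carried over suprafacially from the E alkene (a 3-acetoxy group bridging a C2 cation would likewise send O1 to the opposite face), their absolute configuration follows from the alkene face left open by the chiral anion in the ion pair, and C4 is set by the approach mode and by acid-mediated equilibration and is of no consequence. The step needs regioselectivity (aryl on C2, oxygen on C3), secured by the donor ranking of the two alkene substituents, and chemoselectivity for the styrenyl alkene over the prenyl alkenes, secured by its conjugation to the silyloxyaryl donor, while low temperature and molecular sieves hold the released methanol and keep the ortho-prenyl phenol from cyclising.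

Step 9
Reactants: 13 (2R,3S,4R)-3-acetoxy-4-methoxyflavan (bis-TIPS)
Product: 14 (2R,3S,4R)-4-methoxy-6,8-diprenyl-7-(triisopropylsilyloxy)-2-[3-prenyl-4-(triisopropylsilyloxy)phenyl]chroman-3-ol
Conditions: K2CO3, MeOH/THF, 0 °C to rt
Reagents that add atoms: none
Why: Base-catalysed transesterification (methanolysis of the acetate) is done while C4 is still an ether, so no enolisable or ring-opening-prone ketone meets base, and the hindered triisopropylsilyl aryl ethers are expected to persist.

Step 10
Reactants: 14 (2R,3S,4R)-4-methoxyflavan-3-ol (bis-TIPS)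
Product: 15 (2R,3S)-6,8-diprenyl-7-(triisopropylsilyloxy)-2-[3-prenyl-4-(triisopropylsilyloxy)phenyl]chroman-3,4-diol (C4 epimers)
Conditions: 0.2 M aq. HCl, THF, rt
Reagents that add atoms: water, O
Why: Acid-catalysed SN1 hydrolysis of the benzylic methyl ether through the C4 cation that O1 and the 7-silyloxy group stabilise, so dilute acid at room temperature should suffice, C2 and C3 are not involved, and both C4 epimers are acceptable.

Step 11
Reactants: 15 (2R,3S)-flavan-3,4-diol (bis-TIPS, C4 epimers)
Product: 16 (2R,3R)-3-hydroxy-6,8-diprenyl-7-(triisopropylsilyloxy)-2-[3-prenyl-4-(triisopropylsilyloxy)phenyl]chroman-4-one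
Conditions: activated MnO2, CH2Cl2, rt
Reagents that add atoms: none
Why: Manganese dioxide oxidation is selective for the benzylic 4-hydroxyl over the aliphatic 3-hydroxyl, and both C4 epimers should converge on one ketone under neutral conditions that leave C2 and C3 untouched.

Step 12
Reactants: 16 (2R,3R)-dihydroflavonol bis-TIPS ether
Product: 17 Lespeflorin B3 [(2R,3R)-3,7-dihydroxy-2-(4-hydroxy-3-prenylphenyl)-6,8-diprenylchroman-4-one]
Conditions: TBAF, AcOH (1:1), THF, 0 °C
Reagents that add atoms: none
Why: Fluoride cleavage of both aryl silyl ethers, buffered with acetic acid so that the phenoxides are protonated as they form and the base-labile trans-dihydroflavonol neither ring-opens nor epimerises.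

**Compound list**

1 | 2,4-dihydroxybenzaldehyde | O=Cc1ccc(O)cc1O | starting material
2 | prenyl bromide (1-bromo-3-methylbut-2-ene) | CC(C)=CCBr | starting material
3 | 2,4-dihydroxy-3,5-diprenylbenzaldehyde | O=Cc1cc(CC=C(C)C)c(O)c(CC=C(C)C)c1O | intermediate
4 | 2-hydroxy-3,5-diprenyl-4-(triisopropylsilyloxy)benzaldehyde | O=Cc1cc(CC=C(C)C)c(O[Si](C(C)C)(C(C)C)C(C)C)c(CC=C(C)C)c1O | intermediate
5 | 6-(dimethoxymethyl)-2,4-diprenyl-3-(triisopropylsilyloxy)phenol (ring A acetal) | COC(OC)c1cc(CC=C(C)C)c(O[Si](C(C)C)(C(C)C)C(C)C)c(CC=C(C)C)c1O | intermediate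
6 | 4-hydroxybenzaldehyde | O=Cc1ccc(O)cc1 | starting material
7 | 4-hydroxy-3-prenylbenzaldehyde | O=Cc1ccc(O)c(CC=C(C)C)c1 | intermediate
8 | 3-prenyl-4-(triisopropylsilyloxy)benzaldehyde | O=Cc1ccc(O[Si](C(C)C)(C(C)C)C(C)C)c(CC=C(C)C)c1 | intermediate
9 | 1-(2-methoxyvinyl)-3-prenyl-4-(triisopropylsilyloxy)benzene (E/Z mixture, not isolated) | COC=Cc1ccc(O[Si](C(C)C)(C(C)C)C(C)C)c(CC=C(C)C)c1 | intermediate
10 | 2-[3-prenyl-4-(triisopropylsilyloxy)phenyl]acetaldehyde | O=CCc1ccc(O[Si](C(C)C)(C(C)C)C(C)C)c(CC=C(C)C)c1 | intermediate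
11 | (E)-2-[3-prenyl-4-(triisopropylsilyloxy)phenyl]vinyl acetate | CC(=O)O/C=C/c1ccc(O[Si](C(C)C)(C(C)C)C(C)C)c(CC=C(C)C)c1 | intermediate
12 | 6-(methoxymethylidene)-2,4-diprenyl-3-(triisopropylsilyloxy)cyclohexa-2,4-dien-1-one (methoxy ortho-quinone methide, reacting as its O-protonated ion pair; not isolated) | COC=C1C=C(CC=C(C)C)C(O[Si](C(C)C)(C(C)C)C(C)C)=C(CC=C(C)C)C1=O | intermediate
13 | (2R,3S,4R)-3-acetoxy-4-methoxy-6,8-diprenyl-7-(triisopropylsilyloxy)-2-[3-prenyl-4-(triisopropylsilyloxy)phenyl]chroman | CO[C@@H]1c2cc(CC=C(C)C)c(O[Si](C(C)C)(C(C)C)C(C)C)c(CC=C(C)C)c2O[C@H](c2ccc(O[Si](C(C)C)(C(C)C)C(C)C)c(CC=C(C)C)c2)[C@H]1OC(C)=O | intermediate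
14 | (2R,3S,4R)-4-methoxy-6,8-diprenyl-7-(triisopropylsilyloxy)-2-[3-prenyl-4-(triisopropylsilyloxy)phenyl]chroman-3-ol | CO[C@@H]1c2cc(CC=C(C)C)c(O[Si](C(C)C)(C(C)C)C(C)C)c(CC=C(C)C)c2O[C@H](c2ccc(O[Si](C(C)C)(C(C)C)C(C)C)c(CC=C(C)C)c2)[C@H]1O | intermediate
15 | (2R,3S)-6,8-diprenyl-7-(triisopropylsilyloxy)-2-[3-prenyl-4-(triisopropylsilyloxy)phenyl]chroman-3,4-diol (C4 epimers) | OC1c2cc(CC=C(C)C)c(O[Si](C(C)C)(C(C)C)C(C)C)c(CC=C(C)C)c2O[C@H](c2ccc(O[Si](C(C)C)(C(C)C)C(C)C)c(CC=C(C)C)c2)[C@H]1O | intermediate
16 | (2R,3R)-3-hydroxy-6,8-diprenyl-7-(triisopropylsilyloxy)-2-[3-prenyl-4-(triisopropylsilyloxy)phenyl]chroman-4-one | O=C1c2cc(CC=C(C)C)c(O[Si](C(C)C)(C(C)C)C(C)C)c(CC=C(C)C)c2O[C@H](c2ccc(O[Si](C(C)C)(C(C)C)C(C)C)c(CC=C(C)C)c2)[C@H]1O | intermediate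
17 | Lespeflorin B3, (2R,3R)-3,7-dihydroxy-2-(4-hydroxy-3-prenylphenyl)-6,8-diprenylchroman-4-one | CC(C)=CCc1cc([C@H]2Oc3c(cc(CC=C(C)C)c(O)c3CC=C(C)C)C(=O)[C@@H]2O)ccc1O | target

**Step count and risks**

Total steps: 12. Longest linear sequence: 9 steps (6 to 17, steps 4 to 12); the ring A branch (steps 1 to 3) joins at step 8.

Steps most likely to fail:

1. Step 8 (proposed new method). The acid may ionise the acetal too slowly at low temperature. The methide may be consumed by prenyl alkenes or by self-condensation faster than by the electron-poorer enol ester. The ion pair may discriminate the alkene faces poorly, and the ortho-prenyl phenol may cyclise under the acid. The fallback uses the established chalcone epoxide route to trans-dihydroflavonols; it sets out from 4 and 8 and returns at 16, bypassing 13 to 15. Aldehyde 4 is converted with MOMCl and i-Pr2NEt into its 2-O-methoxymethyl ether F1. Addition of MeMgBr gives the secondary carbinol F2, and Dess–Martin oxidation gives the acetophenone F3. Claisen–Schmidt condensation of F3 with 8 (Ba(OH)2·8H2O, MeOH) gives the (E)-chalcone F4. Juliá–Colonna epoxidation (poly-L-leucine, urea–H2O2, DBU, THF; poly-D-leucine if the sense is opposite) attacks only the enone and should give the (αR,βS)-epoxide F5. HCl in methanol then removes the methoxymethyl group, and the freed phenol opens the epoxide at the benzylic carbon with inversion, which should give 16 with the 2,3-trans (2R,3R) arrangement.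

2. Step 1. O-alkylation, mono-alkylation and dearomatising over-alkylation compete with the double C-alkylation, so the 3,5-isomer may be a minor and hard-to-purify component. The fallback places the prenyl groups by cross-coupling; it sets out from 1 and returns at 3. Bromination (Br2, AcOH) gives 3,5-dibromo-2,4-dihydroxybenzaldehyde F6. MOMCl and i-Pr2NEt give the bis(methoxymethyl) ether F7. Double Stille coupling with tributyl(3-methylbut-2-enyl)stannane and Pd(PPh3)4 in DMF gives the diprenyl bis(methoxymethyl) ether F8. HCl in methanol at room temperature then frees both phenols to give 3.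

3. Step 11. Glycol cleavage of the vicinal diol, or further oxidation towards the flavonol, may compete with the benzylic oxidation. The fallback removes the need for selectivity by masking O3; it sets out from 14 and returns at 17. TBSOTf and 2,6-lutidine give the 3-O-tert-butyldimethylsilyl ether F9. The same dilute acid hydrolysis of the C4 methyl ether gives the 4-ol F10, in which the benzylic hydroxyl is the only free alcohol. Dess–Martin oxidation gives the 3-O-silyl ketone F11, and buffered fluoride (TBAF/AcOH, or HF·pyridine) removes all three silyl groups to give 17.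

**Further compounds**

F1 | step 8 | 2-(methoxymethoxy)-3,5-diprenyl-4-(triisopropylsilyloxy)benzaldehyde | COCOc1c(C=O)cc(CC=C(C)C)c(O[Si](C(C)C)(C(C)C)C(C)C)c1CC=C(C)C
F2 | step 8 | 1-[2-(methoxymethoxy)-3,5-diprenyl-4-(triisopropylsilyloxy)phenyl]ethanol (racemic) | COCOc1c(C(C)O)cc(CC=C(C)C)c(O[Si](C(C)C)(C(C)C)C(C)C)c1CC=C(C)C
F3 | step 8 | 1-[2-(methoxymethoxy)-3,5-diprenyl-4-(triisopropylsilyloxy)phenyl]ethanone | COCOc1c(C(C)=O)cc(CC=C(C)C)c(O[Si](C(C)C)(C(C)C)C(C)C)c1CC=C(C)C
F4 | step 8 | (E)-1-[2-(methoxymethoxy)-3,5-diprenyl-4-(triisopropylsilyloxy)phenyl]-3-[3-prenyl-4-(triisopropylsilyloxy)phenyl]prop-2-en-1-one | COCOc1c(C(=O)/C=C/c2ccc(O[Si](C(C)C)(C(C)C)C(C)C)c(CC=C(C)C)c2)cc(CC=C(C)C)c(O[Si](C(C)C)(C(C)C)C(C)C)c1CC=C(C)C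
F5 | step 8 | (αR,βS)-trans-epoxide of chalcone F4 | COCOc1c(C(=O)[C@@H]2O[C@H]2c2ccc(O[Si](C(C)C)(C(C)C)C(C)C)c(CC=C(C)C)c2)cc(CC=C(C)C)c(O[Si](C(C)C)(C(C)C)C(C)C)c1CC=C(C)C
F6 | step 1 | 3,5-dibromo-2,4-dihydroxybenzaldehyde | O=Cc1cc(Br)c(O)c(Br)c1O
F7 | step 1 | 3,5-dibromo-2,4-bis(methoxymethoxy)benzaldehyde | COCOc1c(C=O)cc(Br)c(OCOC)c1Br
F8 | step 1 | 2,4-bis(methoxymethoxy)-3,5-diprenylbenzaldehyde | COCOc1c(C=O)cc(CC=C(C)C)c(OCOC)c1CC=C(C)C
F9 | step 11 | (2R,3S,4R)-3-(tert-butyldimethylsilyloxy)-4-methoxy-6,8-diprenyl-7-(triisopropylsilyloxy)-2-[3-prenyl-4-(triisopropylsilyloxy)phenyl]chroman | CO[C@@H]1c2cc(CC=C(C)C)c(O[Si](C(C)C)(C(C)C)C(C)C)c(CC=C(C)C)c2O[C@H](c2ccc(O[Si](C(C)C)(C(C)C)C(C)C)c(CC=C(C)C)c2)[C@H]1O[Si](C)(C)C(C)(C)C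
F10 | step 11 | (2R,3S)-3-(tert-butyldimethylsilyloxy)-6,8-diprenyl-7-(triisopropylsilyloxy)-2-[3-prenyl-4-(triisopropylsilyloxy)phenyl]chroman-4-ol (C4 epimers) | OC1c2cc(CC=C(C)C)c(O[Si](C(C)C)(C(C)C)C(C)C)c(CC=C(C)C)c2O[C@H](c2ccc(O[Si](C(C)C)(C(C)C)C(C)C)c(CC=C(C)C)c2)[C@H]1O[Si](C)(C)C(C)(C)C
F11 | step 11 | (2R,3R)-3-(tert-butyldimethylsilyloxy)-6,8-diprenyl-7-(triisopropylsilyloxy)-2-[3-prenyl-4-(triisopropylsilyloxy)phenyl]chroman-4-one | O=C1c2cc(CC=C(C)C)c(O[Si](C(C)C)(C(C)C)C(C)C)c(CC=C(C)C)c2O[C@H](c2ccc(O[Si](C(C)C)(C(C)C)C(C)C)c(CC=C(C)C)c2)[C@H]1O[Si](C)(C)C(C)(C)C
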